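**Retrosynthetic overview**

- Ring C is opened last at O1–C2 and C2–C3 (C2 is a single carbon from DMF). This leads back to 1-(2,4-dihydroxy-5-methoxyphenyl)-2-(3,4,5-trimethoxyphenyl)ethanone.
- Ring A of that ketone is cut at C5–C6 and C4a–C8a (chromone numbering). C6(OMe)–C7(OH)–C8–C8a(O1) is the four-carbon chain of methyl 4-methoxyacetoacetate, used as its 1,3-bis(silyloxy)diene. C5–C4a are the alkyne carbons of 1-(3,4,5-trimethoxyphenyl)but-3-yn-2-one, which already carries C4, C3 and ring B.
- The feature used: ring A carries O1 on C8a, OH on C7, OMe on C6 and the acyl carbon on C4a. This is the oxygen pattern of the keto ester (ester O to C8a, ketone O to C7, ether O to C6), so the 6-OMe/7-OH difference never has to be made on an arene.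
- The diene comes from the keto ester by two silylations; the ynone comes from 3,4,5-trimethoxyphenylacetic acid via its N-methoxy-N-methylamide and ethynylmagnesium bromide.
- Ring order: ring B is bought, ring A is built by (4+2) cycloaddition and aromatisation, ring C is closed by one-carbon annulation.

Key step: step 5

Remark: the enol ether and diene geometries are written as the isomers expected to predominate; all of these C=C bonds end up in aromatic ring A, so any geometric isomer converges on the same product.

**Route**

Step 1
Reactants: 1 methyl 4-methoxy-3-oxobutanoate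
Product: 2 methyl (2Z)-4-methoxy-3-(trimethylsilyloxy)but-2-enoate
Conditions: Me3SiCl, Et3N, toluene, 20 °C, 48 h; filtration under argon, distillation
Reagents that add atoms: chlorotrimethylsilane, C[Si](C)(C)Cl
Why: Soft enolisation of the β-keto ester by Et3N and O-silylation by Me3SiCl (silyl enol ether formation) should give the conjugated 3-silyloxy enoate, the ether and ester groups being inert.

Step 2
Reactants: 2 methyl (2Z)-4-methoxy-3-(trimethylsilyloxy)but-2-enoate
Product: 4 (1Z,3Z)-1,4-dimethoxy-1,3-bis(trimethylsilyloxy)buta-1,3-diene, via lithium dienolate 3 (not isolated)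
Conditions: LiN(iPr)2 (commercial solution), THF, −78 °C; then Me3SiCl, −78 → 20 °C; pentane, filtration under argon, used crude
Reagents that add atoms: chlorotrimethylsilane, C[Si](C)(C)Cl
Why: LiN(iPr)2 should remove a γ-hydrogen of the vinylogous ester at −78 °C and Me3SiCl should trap the extended enolate on oxygen (silyl ketene acetal formation), the established second stage in making 1-alkoxy-1,3-bis(silyloxy)butadienes, the product being kept free of moisture and used at once.

Step 3
Reactants: 5 2-(3,4,5-trimethoxyphenyl)acetic acid
Product: 7 N-methoxy-N-methyl-2-(3,4,5-trimethoxyphenyl)acetamide, via acyl imidazole 6 (not isolated)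
Conditions: carbonyl diimidazole, CH2Cl2, 20 °C; then MeNHOMe·HCl, 20 °C
Reagents that add atoms: N,O-dimethylhydroxylamine hydrochloride, CNOC.Cl
Why: Carbonyl diimidazole should activate the acid as the acyl imidazole, which N,O-dimethylhydroxylamine aminolyses to the Weinreb amide under near-neutral conditions that leave the aryl methyl ethers untouched.

Step 4
Reactants: 7 N-methoxy-N-methyl-2-(3,4,5-trimethoxyphenyl)acetamide; 8 ethynylmagnesium bromide
Product: 10 1-(3,4,5-trimethoxyphenyl)but-3-yn-2-one, via magnesium hemiaminal alkoxide 9 (not isolated)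
Conditions: HC≡CMgBr (0.5 M in THF, 2.5 equiv), THF, 0 → 20 °C; inverse quench into ice-cold 1 M aq. HCl/Et2O; used promptly
Reagents that add atoms: none
Why: In this Weinreb ketone synthesis the alkynyl Grignard reagent should add only once because the magnesium chelate 9 persists until work-up, and the inverse quench into cold acid keeps the released N,O-dimethylhydroxylamine protonated so that it cannot add to the ynone in a conjugate manner.

Step 5
Reactants: 4 (1Z,3Z)-1,4-dimethoxy-1,3-bis(trimethylsilyloxy)buta-1,3-diene; 10 1-(3,4,5-trimethoxyphenyl)but-3-yn-2-one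
Product: 12 1-(2,4-dihydroxy-5-methoxyphenyl)-2-(3,4,5-trimethoxyphenyl)ethan-1-one, via cyclohexa-1,4-diene cycloadduct 11 (not isolated)
Conditions: 4 (2 equiv), toluene, −20 → 20 °C (50 °C if slow), no Lewis acid; then 1 M aq. HCl, THF, 20 °C
Reagents that add atoms: none
Why: The electron-rich diene 4 and the electron-poor terminal ynone 10 should combine in a thermal normal-demand Diels–Alder reaction in which the methoxy-bearing diene terminus, the most nucleophilic carbon because the two ketene acetal oxygens and the central silyloxy group all donate to it, bonds to the terminal alkyne carbon (future C6–C5) and the ketene acetal carbon bonds to the acyl-bearing alkyne carbon (future C8a–C4a), giving cyclohexa-1,4-diene 11. The closest known reaction type is the cycloaddition–aromatisation of 1-alkoxy-1,3-bis(silyloxy)butadienes with acetylenic ketones and esters, which delivers resorcinol derivatives. Ring A is closed by this intermolecular (4+2) cycloaddition, four diene carbons and two alkyne carbons forming the six-membered carbocycle, and a stepwise Mukaiyama–Michael addition followed by closure of the allenyl silyl ether onto the acetal carbon would lead to the same ring. Aqueous acid then cleaves the silyl groups, the hemiketal at C8a collapses to the carbonyl with loss of methanol and the dienone enolises by loss of the C6 hydrogen, so that C8a and C7 appear as free hydroxyls while the C6 methoxy group is kept, C6–H being the only hydrogen whose removal can aromatise the ring. No stereocentre is set, since the two sp3 ring carbons of 11 (C6 and C8a) become aromatic and the diene geometry and facial course therefore do not matter. The step needs the C6–C5/C8a–C4a regiochemistry and addition across the alkyne instead of attack on the ketone carbonyl (a 3+3 course to a salicylate); the matched polarisation of the two partners should secure the first and the absence of any Lewis acid, which leaves the carbonyl unactivated, the second.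

Step 6
Reactants: 12 1-(2,4-dihydroxy-5-methoxyphenyl)-2-(3,4,5-trimethoxyphenyl)ethan-1-one
Product: 14 7-hydroxy-6-methoxy-3-(3,4,5-trimethoxyphenyl)-4H-chromen-4-one (target), via difluoroboron chelate 13 (not isolated)
Conditions: BF3·OEt2, DMF, 20 → 50 °C; then MeSO2Cl, 50 → 80 °C; ice–water
Reagents that add atoms: N,N-dimethylformamide, CN(C)C=O
Why: BF3 should convert the hydrogen-bonded 2-hydroxy ketone into the difluoroboron chelate 13, whose enolisable CH2 is aminomethylenated by the iminium salt formed from DMF and MeSO2Cl (Vilsmeier-type formylation), after which the 2-oxygen adds to the new carbon and dimethylamine is lost to close the pyranone, a known one-pot isoflavone synthesis that tolerates a free 4-hydroxyl group.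

**Compound list**

1 | methyl 4-methoxy-3-oxobutanoate (methyl 4-methoxyacetoacetate) | COCC(=O)CC(=O)OC | starting material
2 | methyl (2Z)-4-methoxy-3-(trimethylsilyloxy)but-2-enoate | COC/C(O[Si](C)(C)C)=C/C(=O)OC | intermediate
3 | lithium (1E,3Z)-1,4-dimethoxy-3-(trimethylsilyloxy)buta-1,3-dien-1-olate (lithium dienolate of 2, not isolated) | CO/C=C(O[Si](C)(C)C)/C=C(/OC)O[Li] | intermediate
4 | (1Z,3Z)-1,4-dimethoxy-1,3-bis(trimethylsilyloxy)buta-1,3-diene | CO/C=C(O[Si](C)(C)C)/C=C(/OC)O[Si](C)(C)C | intermediate
5 | 2-(3,4,5-trimethoxyphenyl)acetic acid | COc1cc(CC(=O)O)cc(OC)c1OC | starting material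
6 | 1-(imidazol-1-yl)-2-(3,4,5-trimethoxyphenyl)ethan-1-one (acyl imidazole, not isolated) | COc1cc(CC(=O)n2ccnc2)cc(OC)c1OC | intermediate
7 | N-methoxy-N-methyl-2-(3,4,5-trimethoxyphenyl)acetamide | CON(C)C(=O)Cc1cc(OC)c(OC)c(OC)c1 | intermediate
8 | ethynylmagnesium bromide | C#C[Mg]Br | starting material
9 | bromomagnesium 2-[methoxy(methyl)amino]-1-(3,4,5-trimethoxyphenyl)but-3-yn-2-olate (racemic tetrahedral adduct, not isolated) | COc1cc(CC(C#C)(O[Mg]Br)N(C)OC)cc(OC)c1OC | intermediate
10 | 1-(3,4,5-trimethoxyphenyl)but-3-yn-2-one | C#CC(=O)Cc1cc(OC)c(OC)c(OC)c1 | intermediate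
11 | 1-[3,6-dimethoxy-4,6-bis(trimethylsilyloxy)cyclohexa-1,4-dien-1-yl]-2-(3,4,5-trimethoxyphenyl)ethan-1-one (racemic, mixture of diastereomers at the two sp3 ring carbons, not isolated) | COC1C=C(C(=O)Cc2cc(OC)c(OC)c(OC)c2)C(OC)(O[Si](C)(C)C)C=C1O[Si](C)(C)C | intermediate
12 | 1-(2,4-dihydroxy-5-methoxyphenyl)-2-(3,4,5-trimethoxyphenyl)ethan-1-one | COc1cc(C(=O)Cc2cc(OC)c(OC)c(OC)c2)c(O)cc1O | intermediate
13 | 2,2-difluoro-7-hydroxy-6-methoxy-4-(3,4,5-trimethoxybenzyl)-1,3,2-benzodioxaborinin-3-ium-2-uide (difluoroboron chelate of 12, not isolated) | COc1cc2c(cc1O)O[B-](F)(F)[O+]=C2Cc1cc(OC)c(OC)c(OC)c1 | intermediate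
14 | 7-hydroxy-6-methoxy-3-(3,4,5-trimethoxyphenyl)-4H-chromen-4-one | COc1cc2c(=O)c(-c3cc(OC)c(OC)c(OC)c3)coc2cc1O | target

**Step count and risks**

Total step count: 6. Longest linear sequence: 4 steps (steps 1, 2, 5, 6 or steps 3, 4, 5, 6).

Steps most likely to fail:

Step 5. The cycloaddition may be outrun by hydrolysis or desilylation of the moisture-sensitive diene or by oligomerisation of the ynone. Regiocontrol may also leak, because the terminal methoxy group donates towards the acetal carbon, and closure may take place at the ketone carbonyl instead of across the alkyne. The fallback sets out from acid 5 and returns at ketone 12. Acid 5 is heated with commercial 4-methoxybenzene-1,3-diol (COc1ccc(O)cc1O) in BF3·OEt2 at 80–90 °C. This Friedel–Crafts acylation should take place at the ring position ortho to one hydroxyl and para to the other, giving 12 directly. No new compound is made on this path (F0).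

Step 4. Conjugate addition of the liberated N,O-dimethylhydroxylamine to the ynone during quench, or enolisation of the arylacetyl unit followed by self-condensation, may consume the product. The fallback sets out from amide 7 and returns at ynone 10. Reduction of 7 with iBu2AlH in THF at −78 °C should give 2-(3,4,5-trimethoxyphenyl)acetaldehyde F1. Addition of ethynylmagnesium bromide 8 at −78 → 0 °C should give 1-(3,4,5-trimethoxyphenyl)but-3-yn-2-ol F2 (racemic). Oxidation with Dess–Martin periodinane in CH2Cl2 at 0 °C should give 10 with no amine present.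

Step 6. Competing Vilsmeier formylation of the two electron-rich arenes, O-formylation of the free 4-hydroxyl or incomplete ring closure may erode the annulation. The fallback sets out from ketone 12 and returns at target 14. Selective benzylation of the non-chelated 4-hydroxyl (BnBr, K2CO3, acetone, 20 °C) should give 1-[4-(benzyloxy)-2-hydroxy-5-methoxyphenyl]-2-(3,4,5-trimethoxyphenyl)ethan-1-one F3. Heating with N,N-dimethylformamide dimethyl acetal in toluene at 80 °C (enaminone formation and cyclisation) should give 7-(benzyloxy)-6-methoxy-3-(3,4,5-trimethoxyphenyl)-4H-chromen-4-one F4. Hydrogenolysis (H2, Pd on carbon (Pd/C), EtOAc/THF, 20 °C, stopped at full debenzylation) should give 14.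

**Further compounds**

F0 | step 5 | none | none
F1 | step 4 | 2-(3,4,5-trimethoxyphenyl)acetaldehyde | COc1cc(CC=O)cc(OC)c1OC
F2 | step 4 | 1-(3,4,5-trimethoxyphenyl)but-3-yn-2-ol (racemic) | C#CC(O)Cc1cc(OC)c(OC)c(OC)c1
F3 | step 6 | 1-[4-(benzyloxy)-2-hydroxy-5-methoxyphenyl]-2-(3,4,5-trimethoxyphenyl)ethan-1-one | COc1cc(C(=O)Cc2cc(OC)c(OC)c(OC)c2)c(O)cc1OCc1ccccc1
F4 | step 6 | 7-(benzyloxy)-6-methoxy-3-(3,4,5-trimethoxyphenyl)-4H-chromen-4-one | COc1cc2c(=O)c(-c3cc(OC)c(OC)c(OC)c3)coc2cc1OCc1ccccc1
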